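**Plan**

- Locants: dibenzofuran numbering for ring A (C1–C4, oxygenated) and ring B (C6–C9); ring C is the catechol-type ring (C1' carries the bridge, C3' the aryl ether, C4' the oxygen); ring D is the para-phenylene.
- Retrosynthesis: first the two O–CH3 bonds, then both aryl–carbon bonds of the C7–CH2–CH2–C1' bridge together. This bridge links ring B and ring C through a symmetric two-carbon unit, so a cis-ethene bis-stannane can be delivered to a bis(aryl iodide) in either orientation.
- The open diiodide is cut at the other bridge (C1–CH2–CH2–ring D) as a Wittig alkene. The furan is cut at O5–C5a (fluoride displacement) and C9a–C9b (Suzuki), the diaryl ether at O–ring D (SNAr).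
- Forward: A–B biaryl, furan closure, Br-to-I exchange, phosphonium salt; C–D diaryl ether; Wittig union and diimide saturation; 18-membered ring by double Stille coupling; hydrogenation; demethylation.
- Stereochemistry: the target has no stereocentre. The only stereo-element on the way, the cis alkene of 21, comes from the distannane and is erased by hydrogenation.

Key step: step 11

Remark: (Z)-1,2-bis(tributylstannyl)ethene 18 is assumed to be purchasable as the pure cis isomer.

**Route**

Step 1
Reactants: 1 3,5-dimethoxybenzaldehyde
Product: 2 2-iodo-3,5-dimethoxybenzaldehyde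
Conditions: NIS (1.0 equiv), TFA (cat.), MeCN, 25 °C
Reagents that add atoms: N-iodosuccinimide, O=C1CCC(=O)N1I
Why: Electrophilic aromatic iodination should go to C2, which is para to one methoxy group and ortho to the other and less crowded than C4 between the two methoxy groups, and one equivalent of NIS limits di-iodination.

Step 2
Reactants: 2 2-iodo-3,5-dimethoxybenzaldehyde; 3 (4-bromo-2-fluorophenyl)boronic acid
Product: 4 2-(4-bromo-2-fluorophenyl)-3,5-dimethoxybenzaldehyde
Conditions: Pd(PPh3)4 (5 mol%), Na2CO3 (2 M aq.), DME, 80 °C
Reagents that add atoms: none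
Why: Suzuki–Miyaura coupling in which zerovalent palladium should insert into the formyl-activated C–I bond of 2 far faster than into the C–Br bond of 3 or 4, so the bromide is carried through.

Step 3
Reactants: 4 2-(4-bromo-2-fluorophenyl)-3,5-dimethoxybenzaldehyde
Product: 5 2-(4-bromo-2-fluorophenyl)-3,5-dihydroxybenzaldehyde
Conditions: BBr3 (4 equiv), CH2Cl2, −78 °C to 25 °C; then H2O
Reagents that add atoms: none
Why: Lewis-acid cleavage of both aryl methyl ethers with BBr3 is standard for methoxybenzaldehydes and should leave the aldehyde, the fluoride and the bromide untouched at or below room temperature.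

Step 4
Reactants: 5 2-(4-bromo-2-fluorophenyl)-3,5-dihydroxybenzaldehyde
Product: 7 7-bromo-3-methoxydibenzofuran-1-carbaldehyde, via dibenzofuranol 6 (not isolated)
Conditions: K2CO3 (3 equiv), NMP, 150 °C; then MeI, 25 °C
Reagents that add atoms: iodomethane, CI
Why: Intramolecular nucleophilic aromatic substitution, in which the phenoxide next to the biaryl bond displaces the ortho' fluoride in a five-membered ring closure (the charge of the addition intermediate is relayed through the biaryl bond to the formyl group), is followed in the same flask by Williamson methylation of the one phenoxide that remains.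

Step 5
Reactants: 7 7-bromo-3-methoxydibenzofuran-1-carbaldehyde
Product: 8 (7-bromo-3-methoxydibenzofuran-1-yl)methanol
Conditions: NaBH4, THF/MeOH, 0 °C
Reagents that add atoms: none
Why: Borohydride reduction of an aryl aldehyde to the benzylic alcohol is chemoselective in the presence of the aryl bromide and the ethers.

Step 6
Reactants: 8 (7-bromo-3-methoxydibenzofuran-1-yl)methanol
Product: 9 (7-iodo-3-methoxydibenzofuran-1-yl)methanol
Conditions: CuI (5 mol%), NaI (2 equiv), trans-N,N'-dimethylcyclohexane-1,2-diamine (10 mol%), 1,4-dioxane, 110 °C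
Reagents that add atoms: sodium iodide, [Na+].[I-]
Why: Copper-catalysed aromatic Finkelstein exchange of an aryl bromide is driven by the poor solubility of NaBr in dioxane, and its base-free conditions should leave the benzylic alcohol alone.

Step 7
Reactants: 9 (7-iodo-3-methoxydibenzofuran-1-yl)methanol
Product: 11 [(7-iodo-3-methoxydibenzofuran-1-yl)methyl]triphenylphosphonium bromide, via benzylic bromide 10 (not isolated)
Conditions: PPh3·HBr (1.05 equiv), MeCN, reflux
Reagents that add atoms: triphenylphosphine hydrobromide, Br.c1ccc(cc1)P(c1ccccc1)c1ccccc1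
Why: One-pot phosphonium salt formation, in which HBr converts the benzylic alcohol into the bromide and triphenylphosphine quaternises it by SN2 displacement, is a standard shortcut for benzylic alcohols and does not touch the aryl iodide.

Step 8
Reactants: 12 5-iodo-2-methoxyphenol; 13 4-fluorobenzaldehyde
Product: 14 4-(5-iodo-2-methoxyphenoxy)benzaldehyde
Conditions: K2CO3, DMF, 120 °C
Reagents that add atoms: none
Why: Nucleophilic aromatic substitution of the para-formyl-activated fluoride by the phenoxide gives the diaryl ether, and with no copper or palladium present the aryl iodide is inert.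

Step 9
Reactants: 11 [(7-iodo-3-methoxydibenzofuran-1-yl)methyl]triphenylphosphonium bromide; 14 4-(5-iodo-2-methoxyphenoxy)benzaldehyde
Product: 16 7-iodo-1-{2-[4-(5-iodo-2-methoxyphenoxy)phenyl]ethenyl}-3-methoxydibenzofuran (E/Z mixture), via ylide 15 (not isolated)
Conditions: KOtBu (1.1 equiv), THF, 0 °C; then 14, 0 °C to 25 °C
Reagents that add atoms: none
Why: Wittig olefination of a semi-stabilised benzylic ylide with an aryl aldehyde joins the two halves, and the expected E/Z mixture is of no consequence because the alkene is saturated in the next step.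

Step 10
Reactants: 16 7-iodo-1-{2-[4-(5-iodo-2-methoxyphenoxy)phenyl]ethenyl}-3-methoxydibenzofuran (E/Z mixture)
Product: 17 7-iodo-1-{2-[4-(5-iodo-2-methoxyphenoxy)phenyl]ethyl}-3-methoxydibenzofuran
Conditions: TsNHNH2 (8 equiv), NaOAc (10 equiv), DME/H2O, reflux
Reagents that add atoms: none
Why: Diimide released from tosylhydrazide transfers H2 to the stilbene by concerted syn addition and leaves the two aryl–iodine bonds intact, which catalytic hydrogenation would cleave.

Step 11
Reactants: 17 7-iodo-1-{2-[4-(5-iodo-2-methoxyphenoxy)phenyl]ethyl}-3-methoxydibenzofuran; 18 (Z)-1,2-bis(tributylstannyl)ethene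
Product: 21 macrocyclic (Z)-stilbene dimethyl ether (asterelin A dimethyl ether with a cis CH=CH in the C7–C1' bridge), via ring-B styrylstannane 19 (not isolated), via ring-C styrylstannane 20 (not isolated)
Conditions: Pd2(dba)3 (10 mol%), AsPh3 (40 mol%), DMF, 60 °C, 2 mM in 17, 18 (1.05 equiv) added by syringe pump over 12 h
Reagents that add atoms: none
Why: Two Stille couplings run in one flask: zerovalent palladium adds oxidatively to an Ar–I bond, the vinyl group is transferred from tin with retention of the double-bond geometry, and reductive elimination forms the aryl–vinyl bond, first between the two reactants (at C7 of ring B or at C1' of ring C, giving 19 or 20) and then within the molecule. The closest known reaction type is the stitching macrocyclisation of a bis-iodide with 1,2-bis(tributylstannyl)ethene. The 18-membered ring closes in the second, intramolecular aryl–vinyl coupling at whichever iodide is left, and the cis geometry of the ethene unit bends the chain so that the palladated aryl carbon can reach the vinyl–tin carbon. No stereocentre is formed; the Z configuration of the new alkene is carried over from 18 and is removed again in step 12. The step needs ring closure to outrun chain growth, which the high dilution and the slow addition of 18 should secure, and it needs no differentiation of the two iodides because the two-carbon unit is symmetric.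

Step 12
Reactants: 21 macrocyclic (Z)-stilbene dimethyl ether
Product: 22 asterelin A dimethyl ether (3-OMe on ring A, 4'-OMe on ring C)
Conditions: H2 (1 atm), 10% Pd/C, EtOAc, 25 °C
Reagents that add atoms: none
Why: Heterogeneous hydrogenation of the cis-stilbene over palladium on carbon, run on material freed of tin residues by a KF wash, should leave the aryl ethers and the dibenzofuran untouched.

Step 13
Reactants: 22 asterelin A dimethyl ether
Product: 23 asterelin A
Conditions: BBr3 (6 equiv), CH2Cl2, −78 °C to 25 °C; then H2O
Reagents that add atoms: none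
Why: BBr3 cleaves the two aryl methyl ethers, while the diaryl ether and the dibenzofuran C–O bonds, which have no alkyl carbon for bromide to attack, should survive.

**Compound list**

1 | 3,5-dimethoxybenzaldehyde | COc1cc(C=O)cc(OC)c1 | starting material
2 | 2-iodo-3,5-dimethoxybenzaldehyde | COc1cc(OC)c(I)c(C=O)c1 | intermediate
3 | (4-bromo-2-fluorophenyl)boronic acid | OB(O)c1ccc(Br)cc1F | starting material
4 | 2-(4-bromo-2-fluorophenyl)-3,5-dimethoxybenzaldehyde | COc1cc(OC)c(-c2ccc(Br)cc2F)c(C=O)c1 | intermediate
5 | 2-(4-bromo-2-fluorophenyl)-3,5-dihydroxybenzaldehyde | Oc1cc(O)c(-c2ccc(Br)cc2F)c(C=O)c1 | intermediate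
6 | 7-bromo-3-hydroxydibenzofuran-1-carbaldehyde | Oc1cc(C=O)c2c(c1)oc1cc(Br)ccc12 | intermediate
7 | 7-bromo-3-methoxydibenzofuran-1-carbaldehyde | COc1cc(C=O)c2c(c1)oc1cc(Br)ccc12 | intermediate
8 | (7-bromo-3-methoxydibenzofuran-1-yl)methanol | COc1cc(CO)c2c(c1)oc1cc(Br)ccc12 | intermediate
9 | (7-iodo-3-methoxydibenzofuran-1-yl)methanol | COc1cc(CO)c2c(c1)oc1cc(I)ccc12 | intermediate
10 | 1-(bromomethyl)-7-iodo-3-methoxydibenzofuran | COc1cc(CBr)c2c(c1)oc1cc(I)ccc12 | intermediate
11 | [(7-iodo-3-methoxydibenzofuran-1-yl)methyl]triphenylphosphonium bromide | COc1cc(C[P+](c2ccccc2)(c2ccccc2)c2ccccc2)c2c(c1)oc1cc(I)ccc12.[Br-] | intermediate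
12 | 5-iodo-2-methoxyphenol | COc1ccc(I)cc1O | starting material
13 | 4-fluorobenzaldehyde | O=Cc1ccc(F)cc1 | starting material
14 | 4-(5-iodo-2-methoxyphenoxy)benzaldehyde | COc1ccc(I)cc1Oc1ccc(C=O)cc1 | intermediate
15 | [(7-iodo-3-methoxydibenzofuran-1-yl)methylidene]triphenylphosphorane | COc1cc(C=P(c2ccccc2)(c2ccccc2)c2ccccc2)c2c(c1)oc1cc(I)ccc12 | intermediate
16 | 7-iodo-1-{2-[4-(5-iodo-2-methoxyphenoxy)phenyl]ethenyl}-3-methoxydibenzofuran (E/Z mixture, geometry left open) | COc1cc(C=Cc2ccc(Oc3cc(I)ccc3OC)cc2)c2c(c1)oc1cc(I)ccc12 | intermediate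
17 | 7-iodo-1-{2-[4-(5-iodo-2-methoxyphenoxy)phenyl]ethyl}-3-methoxydibenzofuran | COc1cc(CCc2ccc(Oc3cc(I)ccc3OC)cc2)c2c(c1)oc1cc(I)ccc12 | intermediate
18 | (Z)-1,2-bis(tributylstannyl)ethene | CCCC[Sn](CCCC)(CCCC)/C=C\[Sn](CCCC)(CCCC)CCCC | starting material
19 | 1-{2-[4-(5-iodo-2-methoxyphenoxy)phenyl]ethyl}-3-methoxy-7-[(Z)-2-(tributylstannyl)ethenyl]dibenzofuran | COc1cc(CCc2ccc(Oc3cc(I)ccc3OC)cc2)c2c(c1)oc1cc(/C=C\[Sn](CCCC)(CCCC)CCCC)ccc12 | intermediate
20 | 7-iodo-3-methoxy-1-[2-(4-{2-methoxy-5-[(Z)-2-(tributylstannyl)ethenyl]phenoxy}phenyl)ethyl]dibenzofuran | COc1cc(CCc2ccc(Oc3cc(/C=C\[Sn](CCCC)(CCCC)CCCC)ccc3OC)cc2)c2c(c1)oc1cc(I)ccc12 | intermediate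
21 | macrocyclic (Z)-stilbene dimethyl ether (cis CH=CH between C7 of ring B and C1' of ring C) | COc1cc2c3c(c1)oc1cc(ccc13)/C=C\c1ccc(OC)c(c1)Oc1ccc(cc1)CC2 | intermediate
22 | asterelin A dimethyl ether | COc1cc2c3c(c1)oc1cc(ccc13)CCc1ccc(OC)c(c1)Oc1ccc(cc1)CC2 | intermediate
23 | asterelin A | Oc1cc2c3c(c1)oc1cc(ccc13)CCc1ccc(O)c(c1)Oc1ccc(cc1)CC2 | target

**Count**

Total steps: 13. Longest linear sequence: 12 (steps 1–7 and 9–13; step 8 is a one-step side branch).

**Steps most likely to fail**

Step 11. Chain growth may outrun ring closure, when a styrylstannane 19 or 20 couples with a second molecule of 17 instead of with its own iodide. The styrylstannane may also isomerise to the trans form or lose tin by protonolysis before it cyclises. The fallback sets out from 17 and closes the ring by olefin metathesis. Two-fold Stille coupling of 17 with tributyl(vinyl)stannane (Pd(PPh3)4, toluene, 100 °C) should give 7-ethenyl-1-{2-[4-(5-ethenyl-2-methoxyphenoxy)phenyl]ethyl}-3-methoxydibenzofuran F1. Ring-closing metathesis of F1 with the second-generation Grubbs catalyst, RuCl2(=CHPh)(H2IMes)(PCy3), at 1 mM in CH2Cl2 at 40 °C releases ethene and should close the same 18-membered ring, rejoining the route at 21. Should the ring close to the trans-stilbene dimethyl ether F2 instead, this is hydrogenated under the conditions of step 12 and the route is rejoined at 22.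

Step 2. Halogen selectivity may be lost: palladium may insert into the C–Br bond of 3 or of 4 while the hindered iodide reacts slowly, which leads to oligoaryls, and the ortho-fluoro boronic acid may protodeboronate. The fallback sets out from 2 and reverses the polarity of the coupling. Miyaura borylation of 2 (bis(pinacolato)diboron, PdCl2(dppf), KOAc, DMSO, 80 °C) should give 3,5-dimethoxy-2-(4,4,5,5-tetramethyl-1,3,2-dioxaborolan-2-yl)benzaldehyde F3. Suzuki coupling of F3 with commercial 4-bromo-2-fluoro-1-iodobenzene (Pd(PPh3)4, Na2CO3 aq., DME, 80 °C) then takes place at the C–I bond. The boron partner now carries no halogen, and the route is rejoined at 4.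

Step 4. Fluoride displacement on ring B may be slow, since no acceptor sits ortho or para to the fluorine, and at the temperature then needed the aldehyde may disproportionate or condense under base. The fallback sets out from 5 and moves the ring closure to the alcohol oxidation level, where much stronger base can be used. Reduction of 5 with NaBH4 (MeOH, 0 °C) should give 4'-bromo-2'-fluoro-6-(hydroxymethyl)biphenyl-2,4-diol F4. Cyclisation of F4 with KOtBu in DMSO at 120 °C should give 7-bromo-1-(hydroxymethyl)dibenzofuran-3-ol F5. Selective methylation of the phenol of F5 (MeI, K2CO3, acetone, reflux) rejoins the route at 8.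

**Further compounds**

F1 | step 11 | 7-ethenyl-1-{2-[4-(5-ethenyl-2-methoxyphenoxy)phenyl]ethyl}-3-methoxydibenzofuran | COc1cc(CCc2ccc(Oc3cc(C=C)ccc3OC)cc2)c2c(c1)oc1cc(C=C)ccc12
F2 | step 11 | macrocyclic (E)-stilbene dimethyl ether (trans isomer of 21) | COc1cc2c3c(c1)oc1cc(ccc13)/C=C/c1ccc(OC)c(c1)Oc1ccc(cc1)CC2
F3 | step 2 | 3,5-dimethoxy-2-(4,4,5,5-tetramethyl-1,3,2-dioxaborolan-2-yl)benzaldehyde | COc1cc(OC)c(B2OC(C)(C)C(C)(C)O2)c(C=O)c1
F4 | step 4 | 4'-bromo-2'-fluoro-6-(hydroxymethyl)biphenyl-2,4-diol | OCc1cc(O)cc(O)c1-c1ccc(Br)cc1F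
F5 | step 4 | 7-bromo-1-(hydroxymethyl)dibenzofuran-3-ol | OCc1cc(O)cc2oc3cc(Br)ccc3c12
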